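**Plan**

- Retrosynthesis: the two O–CH3 bonds on ring B are cut last. The strategic cut dismantles ring A at three C–C bonds: C(OAr)–CH on the chain side and C(OH)–CH between the two oxygenated carbons (both from a ketene–alkyne [2+2]), and C(OH)–CH on the chain side (from a 6π closure). This opens the 20-membered ring and leaves a 3-alkylcyclobutenone tethered to a terminal aryloxyacetylene.
- Further cuts: the bond from chain carbon 12 to the four-membered ring (Grignard addition to 3-ethoxycyclobutenone), the O–C(sp) bond of the alkynyl ether (phenol plus trichloroethylene), and the benzylic C1–C2 bond of the chain (Wittig).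
- Forward: ring B is bought as syringaldehyde; the twelve-carbon chain is joined by Wittig olefination and hydrogenation; the phenol oxygen is vinylated, the chain end brominated and coupled to the four-carbon ring; ring A and the macrocycle then form in one thermal cascade; demethylation ends the route.
- Enabling feature: ring A is a 1,3,5-trisubstituted benzene carrying OH, the diaryl-ether oxygen and chain carbon 12, all mutually meta. A 3-alkylcyclobutenone (supplying C–OH, two CH and the alkyl-bearing carbon) and an oxygen-substituted terminal alkyne (supplying C–O and the CH between the oxygens) give exactly this pattern. The ring-B O–aryl bond, flanked by two oxygenated ortho carbons, is therefore the original phenol oxygen and is never made by C–O coupling.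
- Stereochemistry: the target has no stereocentre and no stereogenic double bond; alkene geometries of intermediates are erased on the way.

Key step: step 8

Remark: compound 6 is drawn as its expected major Z isomer and the dichlorovinyl ethers as E; both geometries disappear later (steps 4 and 7). 3-Ethoxycyclobut-2-en-1-one is taken as a purchasable reagent.

**Route**

Step 1
Reactants: 1 11-bromoundecan-1-ol
Product: 2 (11-hydroxyundecyl)triphenylphosphonium bromide
Conditions: PPh3, MeCN, reflux
Reagents that add atoms: triphenylphosphine, c1ccc(cc1)P(c1ccccc1)c1ccccc1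
Why: SN2 quaternisation of triphenylphosphine by the primary bromide should proceed cleanly, the remote hydroxyl being a spectator.

Step 2
Reactants: 3 syringaldehyde
Product: 4 4-benzyloxy-3,5-dimethoxybenzaldehyde
Conditions: BnBr, K2CO3, DMF, 60 °C
Reagents that add atoms: benzyl bromide, BrCc1ccccc1
Why: Williamson etherification of the acidic phenol keeps the aldehyde from becoming an unreactive phenoxide under the basic Wittig conditions, and the benzyl group is removed at no extra cost in step 4.

Step 3
Reactants: 2 (11-hydroxyundecyl)triphenylphosphonium bromide; 4 4-benzyloxy-3,5-dimethoxybenzaldehyde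
Product: 6 (Z)-12-(4-benzyloxy-3,5-dimethoxyphenyl)dodec-11-en-1-ol, via ylide alkoxide 5 (not isolated)
Conditions: NaN(SiMe3)2 (2.05 equiv), THF, 0 °C; 4, −78 °C to rt; then H2O
Reagents that add atoms: none
Why: Wittig olefination with a non-stabilised ylide whose hydroxyl is held as the sodium alkoxide by the second equivalent of base should give the alkene (mainly Z, of no consequence since it is saturated next).

Step 4
Reactants: 6 (Z)-12-(4-benzyloxy-3,5-dimethoxyphenyl)dodec-11-en-1-ol
Product: 7 4-(12-hydroxydodecyl)-2,6-dimethoxyphenol
Conditions: H2 (1 atm), Pd/C, EtOAc/EtOH, rt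
Reagents that add atoms: none
Why: Heterogeneous catalytic hydrogenation should saturate the styrenyl double bond and hydrogenolyse the benzyl ether in one operation, leaving the methyl ethers and the primary alcohol untouched.

Step 5
Reactants: 7 4-(12-hydroxydodecyl)-2,6-dimethoxyphenol
Product: 8 12-{4-[(E)-1,2-dichloroethenyloxy]-3,5-dimethoxyphenyl}dodecan-1-ol
Conditions: Cl2C=CHCl (1.5 equiv), K2CO3, DMF, 70 °C
Reagents that add atoms: trichloroethylene, ClC=C(Cl)Cl
Why: Base-mediated vinylation of a phenol with trichloroethylene: K2CO3 generates dichloroacetylene in the flask and only the phenoxide (not the un-ionised primary alcohol) adds to it, anti protonation giving the (E)-1,2-dichlorovinyl ether, a standard masked aryloxyacetylene.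

Step 6
Reactants: 8 12-{4-[(E)-1,2-dichloroethenyloxy]-3,5-dimethoxyphenyl}dodecan-1-ol
Product: 9 5-(12-bromododecyl)-2-[(E)-1,2-dichloroethenyloxy]-1,3-dimethoxybenzene
Conditions: CBr4, PPh3, CH2Cl2, 0 °C
Reagents that add atoms: carbon tetrabromide, BrC(Br)(Br)Br
Why: Appel bromination of the primary alcohol (SN2 on the alkoxyphosphonium ion) runs under neutral conditions that should leave the dichlorovinyl ether intact.

Step 7
Reactants: 9 5-(12-bromododecyl)-2-[(E)-1,2-dichloroethenyloxy]-1,3-dimethoxybenzene; 10 3-ethoxycyclobut-2-en-1-one
Product: 14 3-{12-[4-(ethynyloxy)-3,5-dimethoxyphenyl]dodecyl}cyclobut-2-en-1-one, via Grignard reagent 11 (not isolated), via magnesium alkoxide adduct 12 (not isolated), via lithium alkynyl ether 13 (not isolated)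
Conditions: Mg, THF, 35 °C; 10 (1.05 equiv), −78 to 0 °C; n-BuLi (2.3 equiv), −78 to −40 °C; then 0.5 M aq. HCl, THF, 0 °C, short contact
Reagents that add atoms: water, O
Why: Stork–Danheiser-type 1,2-addition of the Grignard reagent to the vinylogous ester gives a tertiary alkoxide that masks the carbonyl while n-BuLi converts the dichlorovinyl ether into the lithium alkynyl ether (deprotonation, loss of chloride, chlorine–lithium exchange on the chloroalkyne); cold dilute acid then protonates the acetylide and ionises the tertiary allylic alcohol to an ethoxy-stabilised cation whose hydration and loss of ethanol should release the 3-alkylcyclobutenone faster than the less basic aryloxyalkyne is hydrated.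

Step 8
Reactants: 14 3-{12-[4-(ethynyloxy)-3,5-dimethoxyphenyl]dodecyl}cyclobut-2-en-1-one
Product: 19 ring-B dimethyl ether of the target (20-membered macrocyclic diaryl ether; ring A free phenol), via vinylketene 15 (not isolated), via macrocyclic vinylcyclobutenone 16 (not isolated), via dienylketene 17 (not isolated), via cyclohexadienone 18 (not isolated)
Conditions: toluene, 110 °C, syringe-pump addition of 14 to about 1 mM final concentration; then K2CO3, MeOH, rt
Reagents that add atoms: none
Why: Proposed new method: heating opens the cyclobutenone of 14 reversibly (4π electrocyclic) to vinylketene 15, whose C=C=O unit adds [2+2] across the electron-rich ynol ether (ketene carbonyl carbon to the alkyne CH, ketene α-carbon to the oxygen-bearing alkyne carbon) to give 16, which opens (4π) to dienylketene 17, closes (6π) to dienone 18 and tautomerises irreversibly to phenol 19. The closest known reaction type is the intermolecular Danheiser benzannulation of 3-alkylcyclobutenones with alkoxy- and siloxyalkynes, which gives 5-alkylresorcinol monoethers; the aryloxy terminal alkyne and the tethered, macrocyclising mode are the untested extensions. The 20-membered ring closes in the ketene–alkyne [2+2] cycloaddition, end to end across a strain-free twelve-methylene tether, and ring A closes in the 6π electrocyclisation of 17, in which the former cyclobutenone CH2 bonds to the ketene carbon. No stereocentre remains in 19, since the only sp3 ring carbon created (in 16) is lost on ring opening. The step needs the regiochemistry that sets OH, OAr and the chain mutually meta, which the polarisation of the ynol ether dictates, and intramolecular over intermolecular ketene capture, which slow addition to about 1 mM and the low stationary concentration of the reversibly formed ketene should favour. The aryl alkynyl ether has no β-C–H for retro-ene loss of the alkyne and both ortho positions of ring B are blocked by OMe, and the closing K2CO3/MeOH treatment merely cleaves any aryl ester that arises if a product phenol has trapped a ketene.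

Step 9
Reactants: 19 ring-B dimethyl ether of the target
Product: 20 CNP0314249.0 (20-membered macrocycle: ring A 1,3,5-trisubstituted with OH, ether O and chain; ring B 2,6-dihydroxy-4-alkylphenyl ether; twelve CH2 between the rings)
Conditions: BBr3 (6 equiv), CH2Cl2, −78 °C to rt; then H2O
Reagents that add atoms: none
Why: Lewis-acid cleavage of aryl methyl ethers (boron coordination, then SN2 attack of bromide on the methyl group) should free both ring-B hydroxyls, while the diaryl ether, which has no sp3 carbon on oxygen, and the saturated chain are inert.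

**Compound list**

1 | 11-bromoundecan-1-ol | OCCCCCCCCCCCBr | starting material
2 | (11-hydroxyundecyl)triphenylphosphonium bromide | OCCCCCCCCCCC[P+](c1ccccc1)(c1ccccc1)c1ccccc1.[Br-] | intermediate
3 | syringaldehyde (4-hydroxy-3,5-dimethoxybenzaldehyde) | COc1cc(C=O)cc(OC)c1O | starting material
4 | 4-benzyloxy-3,5-dimethoxybenzaldehyde | COc1cc(C=O)cc(OC)c1OCc1ccccc1 | intermediate
5 | sodium alkoxide of (11-hydroxyundecylidene)triphenylphosphorane (formed in the flask) | [Na+].[O-]CCCCCCCCCCC=P(c1ccccc1)(c1ccccc1)c1ccccc1 | intermediate
6 | (Z)-12-(4-benzyloxy-3,5-dimethoxyphenyl)dodec-11-en-1-ol | COc1cc(/C=C\CCCCCCCCCCO)cc(OC)c1OCc1ccccc1 | intermediate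
7 | 4-(12-hydroxydodecyl)-2,6-dimethoxyphenol | COc1cc(CCCCCCCCCCCCO)cc(OC)c1O | intermediate
8 | 12-{4-[(E)-1,2-dichloroethenyloxy]-3,5-dimethoxyphenyl}dodecan-1-ol | COc1cc(CCCCCCCCCCCCO)cc(OC)c1O/C(Cl)=C\Cl | intermediate
9 | 5-(12-bromododecyl)-2-[(E)-1,2-dichloroethenyloxy]-1,3-dimethoxybenzene | COc1cc(CCCCCCCCCCCCBr)cc(OC)c1O/C(Cl)=C\Cl | intermediate
10 | 3-ethoxycyclobut-2-en-1-one | CCOC1=CC(=O)C1 | starting material
11 | {12-[4-((E)-1,2-dichloroethenyloxy)-3,5-dimethoxyphenyl]dodecyl}magnesium bromide (formed in the flask) | COc1cc(CCCCCCCCCCCC[Mg]Br)cc(OC)c1O/C(Cl)=C\Cl | intermediate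
12 | bromomagnesium alkoxide of the 1-alkyl-3-ethoxycyclobut-2-en-1-ol adduct, dichlorovinyl ether intact (formed in the flask) | COc1cc(CCCCCCCCCCCCC2(O[Mg]Br)C=C(OCC)C2)cc(OC)c1O/C(Cl)=C\Cl | intermediate
13 | the same alkoxide carrying the lithium aryloxyacetylide (formed in the flask) | COc1cc(CCCCCCCCCCCCC2(O[Mg]Br)C=C(OCC)C2)cc(OC)c1OC#C[Li] | intermediate
14 | 3-{12-[4-(ethynyloxy)-3,5-dimethoxyphenyl]dodecyl}cyclobut-2-en-1-one | COc1cc(CCCCCCCCCCCCC2=CC(=O)C2)cc(OC)c1OC#C | intermediate
15 | 3-{12-[4-(ethynyloxy)-3,5-dimethoxyphenyl]dodecyl}buta-1,3-dien-1-one (vinylketene, transient) | COc1cc(CCCCCCCCCCCCC(=C)C=C=O)cc(OC)c1OC#C | intermediate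
16 | macrocyclic 3-aryloxy-4-(alk-1-en-2-yl)cyclobut-2-en-1-one, 20-membered ring closed, racemic at the sp3 ring carbon (transient) | COc1cc2cc(OC)c1OC1=CC(=O)C1C(=C)CCCCCCCCCCCC2 | intermediate
17 | macrocyclic dienylketene with ketene and vinylidene termini cis across the central double bond (transient) | COc1cc2cc(OC)c1OC(/C=C=O)=C/C(=C)CCCCCCCCCCCC2 | intermediate
18 | macrocyclic 3-aryloxy-5-alkylcyclohexa-2,4-dien-1-one (transient keto tautomer of 19) | COc1cc2cc(OC)c1OC1=CC(=O)CC(=C1)CCCCCCCCCCCC2 | intermediate
19 | macrocyclic diaryl ether, ring A free phenol, ring B 2,6-dimethoxy | Oc1cc2cc(c1)Oc1c(OC)cc(cc1OC)CCCCCCCCCCCC2 | intermediate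
20 | CNP0314249.0 | Oc1cc2cc(c1)Oc1c(O)cc(cc1O)CCCCCCCCCCCC2 | target

**Count and risks**

Total step count: 9. Longest linear sequence: 8 steps (from 3 through steps 2 to 9, or equally from 1 through steps 1 and 3 to 9).

Steps most likely to fail:

Step 8 (proposed new method). What may go wrong: the 20-membered closure has no entropic help, so capture of the vinylketene between molecules (ketene dimerisation, ketene–alkyne oligomerisation) or thermal polymerisation of the terminal aryloxyalkyne may outrun it. Fallback with known chemistry, setting out from 7 and returning at 20: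
- Appel bromination of 7 (CBr4, PPh3) would give 4-(12-bromododecyl)-2,6-dimethoxyphenol F1.
- Bromine–magnesium exchange on 1,3-dibromo-5-methoxybenzene with i-PrMgCl·LiCl would give (3-bromo-5-methoxyphenyl)magnesium chloride F2.
- F2 would be coupled with F1 (phenol first deprotonated with one equivalent of i-PrMgCl) under Li2CuCl4 catalysis in THF, a copper-catalysed alkyl–aryl Kumada-type coupling, to give 4-[12-(3-bromo-5-methoxyphenyl)dodecyl]-2,6-dimethoxyphenol F3.
- Intramolecular Ullmann diaryl ether synthesis (CuO, K2CO3, pyridine, reflux, high dilution) would close the ring to the macrocyclic trimethyl ether F4.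
- BBr3 would cleave all three methyl ethers of F4 to 20.

Step 7. What may go wrong: during magnesium insertion the new organomagnesium may attack the dichlorovinyl ether of another molecule (dehydrochlorination or metal–halogen exchange), or the aryloxyalkyne may be hydrated in the acidic release of the enone. Fallback, setting out from 9 and returning at 14, in which the alkyne is unmasked and capped before any magnesium is present:
- n-BuLi (2.1 equiv, THF, −78 °C; the primary bromide is inert at this temperature) followed by Me3SiCl would give {[4-(12-bromododecyl)-2,6-dimethoxyphenoxy]ethynyl}trimethylsilane F5.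
- Magnesium insertion, addition to 10 and release of the enone on oxalic-acid-doped silica gel would give 3-(12-{3,5-dimethoxy-4-[(trimethylsilyl)ethynyloxy]phenyl}dodecyl)cyclobut-2-en-1-one F6.
- Bu4NF buffered with AcOH in THF at −20 °C would remove the silyl cap to give 14.

Step 5. What may go wrong: slow addition of the doubly ortho-flanked phenoxide, so that forcing conditions bring vinylation of the primary hydroxyl and base-induced loss of material. Fallback, setting out from 3 and returning at 8, in which the vinyl ether is made on the cheap aldehyde that carries no second nucleophile: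
- 3 with trichloroethylene and K2CO3 in DMF would give 4-[(E)-1,2-dichloroethenyloxy]-3,5-dimethoxybenzaldehyde F7.
- Addition of ylide 5 (from 2) to F7 at −78 °C, the aldehyde kept in excess, would give (Z)-12-{4-[(E)-1,2-dichloroethenyloxy]-3,5-dimethoxyphenyl}dodec-11-en-1-ol F8.
- Diimide (2-nitrobenzenesulfonylhydrazide, Et3N, CH2Cl2, rt) would reduce the disubstituted alkene of F8 without touching the C–Cl bonds and deliver 8; steps 2 and 4 are then not needed.

**Further compounds**

F1 | step 8 | 4-(12-bromododecyl)-2,6-dimethoxyphenol | COc1cc(CCCCCCCCCCCCBr)cc(OC)c1O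
F2 | step 8 | (3-bromo-5-methoxyphenyl)magnesium chloride | COc1cc(Br)cc([Mg]Cl)c1
F3 | step 8 | 4-[12-(3-bromo-5-methoxyphenyl)dodecyl]-2,6-dimethoxyphenol | COc1cc(Br)cc(CCCCCCCCCCCCc2cc(OC)c(O)c(OC)c2)c1
F4 | step 8 | trimethyl ether of the target (ring A methoxy, ring B 2,6-dimethoxy macrocycle) | COc1cc2cc(c1)Oc1c(OC)cc(cc1OC)CCCCCCCCCCCC2
F5 | step 7 | {[4-(12-bromododecyl)-2,6-dimethoxyphenoxy]ethynyl}trimethylsilane | COc1cc(CCCCCCCCCCCCBr)cc(OC)c1OC#C[Si](C)(C)C
F6 | step 7 | 3-(12-{3,5-dimethoxy-4-[(trimethylsilyl)ethynyloxy]phenyl}dodecyl)cyclobut-2-en-1-one | COc1cc(CCCCCCCCCCCCC2=CC(=O)C2)cc(OC)c1OC#C[Si](C)(C)C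
F7 | step 5 | 4-[(E)-1,2-dichloroethenyloxy]-3,5-dimethoxybenzaldehyde | COc1cc(C=O)cc(OC)c1O/C(Cl)=C\Cl
F8 | step 5 | (Z)-12-{4-[(E)-1,2-dichloroethenyloxy]-3,5-dimethoxyphenyl}dodec-11-en-1-ol | COc1cc(/C=C\CCCCCCCCCCO)cc(OC)c1O/C(Cl)=C\Cl
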